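A direct plan would make the cis-β-lactone A1 by asymmetric ketene–aldehyde cycloaddition, desaturate it through the selenoxide to the alkylidene β-lactones A2 (Z) and A3 (E), saponify A3 to the hydroxy acid A4, open A2 with the dianion of A4, close the enol lactone with AgNO3 to the alkynyl ester A5 and hydrate the alkyne of A5 with Ph3PAuCl/AgSbF6.
Its weakest steps would be:
(1) the selenoxide elimination: two steps for one C=C bond whose geometry would be left to chance, although one half needs Z and the other E;
(2) the union of A2 and A4 by lactone opening: an untested acylation, open to conjugate addition and oligomer formation, run on both advanced fragments;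
(3) the final alkyne hydration of A5: run on the precious ester beside an enol lactone, an allylic ester and an epimerisable α-ketol centre.

**Plan of the new route**
Cuts: the ester C(acyl)–O bond between the halves (plain acylation of the finished lactone alcohol 11 with keto acid 21); in each half the C–CO2H bond (alkenyllithium + CO2), the trisubstituted alkene (back to an alkyne: cis-hydrostannation for the E lactone half, trans-hydrostannation for the Z acyl half) and the carbinol–alkyne C–C bond (enal + terminal alkyne, Zn-ProPhenol).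
Feature used: in both halves the alkene carbon that bears the carboxyl (C3 of the oxolan-2-one; C2 of the hexadec-2-enoyl chain) is bonded directly to the oxygenated stereocentre (ring C4; C1 of the 1-hydroxy-2-oxopropyl group). In the alkyne precursor of the acyl half that oxygen is a free propargylic OH, which steers tin, then CO2, onto the neighbouring alkyne carbon and H trans onto the chain carbon.
Ring order: the only ring, the oxolan-2-one, is closed at the monomer stage (O1–C5, step 5), and the methyl ketone is unmasked (step 9), before the halves are joined.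
Weak steps gone: no olefin-forming elimination (each geometry follows from the syn or anti course of an alkyne addition), no lactone-opening coupling, no alkyne hydration on the final ester (the last step is a silyl ether cleavage).

Key step: step 7

Assumptions: pentadec-1-yne, ethynyl(trimethyl)silane and methacrolein are commercial. (S,S)-ProPhenol (2,6-bis{[(2S)-2-(hydroxydiphenylmethyl)pyrrolidin-1-yl]methyl}-4-methylphenol) is taken to deliver an alkynylzinc to the Si face of an α-branched enal; (R,R)-ProPhenol is its enantiomer. If the first run (Mosher ester analysis) shows the opposite sense, the two ligands are exchanged between steps 3 and 6. Cp* = η5-C5Me5; EDC·HCl = N-(3-dimethylaminopropyl)-N′-ethylcarbodiimide hydrochloride.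

**Step 1**
Reactants: 1 pentadec-1-yne
Product: 3 hexadec-2-ynal, via lithium pentadec-1-yn-1-ide 2 (not isolated)
Conditions: n-BuLi (1.05 equiv), THF, −40 °C; DMF (2 equiv), −40 °C → rt; inverse quench into 10% aq. KH2PO4/MTBE, 5 °C
Reagents that add atoms: N,N-dimethylformamide, CN(C)C=O
Why: Formylation of a lithium acetylide with DMF is a standard route to 2-alkynals, and the inverse quench into phosphate buffer should release the aldehyde from the hemiaminolate without conjugate addition of dimethylamine.

**Step 2**
Reactants: 3 hexadec-2-ynal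
Product: 4 (2E)-2-(tributylstannyl)hexadec-2-enal
Conditions: Pd(PPh3)4 (2 mol %), Bu3SnH (1.05 equiv, slow addition), THF, 0 °C
Reagents that add atoms: tributyltin hydride, CCCC[SnH](CCCC)CCCC
Why: Palladium-catalysed hydrostannation of a conjugated alkyne adds Sn–H syn with tin on the carbon α to the carbonyl, so the tridecyl chain should end cis to the formyl carbon (later lactone C4) and trans to tin (later the C2 carboxyl), which is the E geometry of the lactone half.

**Step 3**
Reactants: 4 (2E)-2-(tributylstannyl)hexadec-2-enal; 5 ethynyl(trimethyl)silane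
Product: 6 (3R,4E)-4-(tributylstannyl)-1-(trimethylsilyl)octadec-4-en-1-yn-3-ol
Conditions: (R,R)-ProPhenol (20 mol %), Ph3P=O (40 mol %), Me2Zn (3 equiv), 5 (3 equiv), toluene, 4 °C; aq. NH4Cl
Reagents that add atoms: none
Why: Zn-ProPhenol asymmetric alkynylation of an α-branched enal, in which the dinuclear zinc catalyst binds the aldehyde and the alkynylzinc made from 5 and Me2Zn; 1,2-addition to the Re face should set the (3R) carbinol (later lactone C4), and the alkenyl–tin bond is inert to organozincs.

**Step 4**
Reactants: 6 (3R,4E)-4-(tributylstannyl)-1-(trimethylsilyl)octadec-4-en-1-yn-3-ol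
Product: 9 (2E)-2-[(1S)-1-hydroxy-3-(trimethylsilyl)prop-2-yn-1-yl]hexadec-2-enoic acid, via dilithio species 7 (not isolated), via dilithium carboxylate 8 (not isolated)
Conditions: MeLi (2.3 equiv), THF, −78 → −40 °C; CO2 (dried gas), −78 °C; 1 M HCl to pH 3, 0 °C
Reagents that add atoms: carbon dioxide, O=C=O; methyllithium, [Li]C (only the Li of 7 and 8)
Why: After deprotonation of the hydroxyl, tin–lithium exchange gives a configurationally stable alkenyllithium that is carboxylated with retention, so CO2H takes the place of tin trans to the chain; the carbinol centre is not touched (its descriptor changes only through the priorities) and the alkynylsilane should survive MeLi at low temperature.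

**Step 5**
Reactants: 9 (2E)-2-[(1S)-1-hydroxy-3-(trimethylsilyl)prop-2-yn-1-yl]hexadec-2-enoic acid
Product: 11 (3E,4S)-4-hydroxy-5-methylidene-3-tetradecylideneoxolan-2-one, via desilylated alkynoic acid 10 (not isolated)
Conditions: AgNO3 (20 mol %), acetone/H2O 10:1, rt, dark
Reagents that add atoms: none
Why: Monovalent silver should first remove the alkynyl SiMe3 group via the silver acetylide and then catalyse the 5-exo-dig cycloisomerisation of the 4-pentynoic acid unit (O1–C5 bond), which gives the γ-methylene lactone without touching C4 or the E alkene.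

**Step 6**
Reactants: 1 pentadec-1-yne; 12 methacrolein (2-methylprop-2-enal)
Product: 13 (3R)-2-methyloctadec-1-en-4-yn-3-ol
Conditions: (S,S)-ProPhenol (20 mol %), Ph3P=O (40 mol %), Me2Zn (3 equiv), 1 (2.5 equiv, excess recovered), 12 (1 equiv), toluene, 4 °C; aq. NH4Cl
Reagents that add atoms: none
Why: The same Zn-ProPhenol alkynylation with the antipodal ligand, now adding an alkylacetylene to the Si face of methacrolein, should set the (3R) carbinol that becomes the (S) α-ketol centre of the acyl half; the isopropenyl group is the latent acetyl group.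

**Step 7**
Reactants: 13 (3R)-2-methyloctadec-1-en-4-yn-3-ol
Product: 17 (2Z)-2-[(1R)-1-hydroxy-2-methylprop-2-en-1-yl]hexadec-2-enoic acid, via alkenylstannane 14 (not isolated), via dilithio species 15 (not isolated), via dilithium carboxylate 16 (not isolated)
Conditions: [Cp*RuCl]4 (1.25 mol %), Bu3SnH (1.05 equiv, slow addition), CH2Cl2, rt; solvent exchange to THF; MeLi (2.4 equiv), −78 → −40 °C; CO2 (dried gas), −78 °C; 1 M HCl to pH 3, 0 °C
Reagents that add atoms: carbon dioxide, O=C=O; tributyltin hydride, CCCC[SnH](CCCC)CCCC (supplies the tin of 14, which leaves again in the exchange); methyllithium, [Li]C (only the Li of 15 and 16)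
Why: The [Cp*RuCl] fragment binds the alkyne of 13 and the Sn–H bond in one coordination sphere while the propargylic O–H hydrogen-bonds to the Ru–Cl unit, so that hydrogen is delivered to the distal carbon C5 and, through an η2-vinyl (metallacyclopropene) intermediate, tin arrives on the proximal carbon C4 from the opposite face; the closest known reaction type is the hydroxyl-directed ruthenium-catalysed trans-hydrostannation of propargylic alcohols. No ring is closed and no stereocentre is formed: what is created is the Z-trisubstituted alkene (chain and tin cis), fixed by the anti course of the addition, and the C3 carbinol from step 6 is not touched. Tin–lithium exchange with MeLi (after deprotonation of the OH) and carboxylation then replace tin by CO2H with retention, as known for alkenylstannanes, so the whole operation is a formal trans-hydrocarboxylation of the alkyne with CO2. The step needs regioselectivity (tin, hence carboxyl, on C4 and not C5), anti stereoselectivity and chemoselectivity for the alkyne over the 1,1-disubstituted alkene; the free hydroxyl next to the alkyne should secure the first, the ruthenium mechanism the second and the inertness of this catalyst towards alkenes the third.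

**Step 8**
Reactants: 17 (2Z)-2-[(1R)-1-hydroxy-2-methylprop-2-en-1-yl]hexadec-2-enoic acid
Product: 19 (2Z)-2-{(1R)-2-methyl-1-[(triethylsilyl)oxy]prop-2-en-1-yl}hexadec-2-enoic acid, via triethylsilyl ester 18 (not isolated)
Conditions: Et3SiCl (2.4 equiv), imidazole (5 equiv), CH2Cl2, 0 °C → rt; then THF/H2O 4:1, rt (hydrolysis of the silyl ester only)
Reagents that add atoms: chlorotriethylsilane, CC[Si](Cl)(CC)CC
Why: Silylation of both OH and CO2H followed by selective hydrolysis of the labile silyl ester should leave the secondary triethylsilyl ether, which blocks β-lactone formation and self-acylation in the later esterification.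

**Step 9**
Reactants: 19 (2Z)-2-{(1R)-2-methyl-1-[(triethylsilyl)oxy]prop-2-en-1-yl}hexadec-2-enoic acid
Product: 21 (2Z)-2-{(1S)-2-oxo-1-[(triethylsilyl)oxy]propyl}hexadec-2-enoic acid, via secondary ozonide 20 (not isolated)
Conditions: O3 (1.0 equiv, Sudan Red 7B as end-point indicator), CH2Cl2, −78 °C; Me2S (5 equiv), −78 °C → rt
Reagents that add atoms: ozone, [O-][O+]=O
Why: Chemoselective ozonolysis, in which the electron-rich 1,1-disubstituted isopropenyl alkene should react far faster than the conjugated trisubstituted acrylic acid alkene, unmasks the methyl ketone; the silyloxy centre is not touched and becomes S only because the priorities change.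

**Step 10**
Reactants: 11 (3E,4S)-4-hydroxy-5-methylidene-3-tetradecylideneoxolan-2-one; 21 (2Z)-2-{(1S)-2-oxo-1-[(triethylsilyl)oxy]propyl}hexadec-2-enoic acid
Product: 23 (3S,4E)-2-methylidene-5-oxo-4-tetradecylideneoxolan-3-yl (2Z)-2-{(1S)-2-oxo-1-[(triethylsilyl)oxy]propyl}hexadec-2-enoate, via O-acylisourea 22 (not isolated)
Conditions: 11 (1.0 equiv), 21 (1.2 equiv), EDC·HCl (1.5 equiv), DMAP (0.3 equiv), CH2Cl2, 0 °C → rt
Reagents that add atoms: none
Why: Steglich esterification through the O-acylisourea and the acylpyridinium ion acylates the free secondary hydroxyl of 11 with only catalytic DMAP as base, so the enolisable silyloxy ketone centre and the Z alkene of 21 should be preserved, and no C–O bond at a stereocentre is broken.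

**Step 11**
Reactants: 23 (3S,4E)-2-methylidene-5-oxo-4-tetradecylideneoxolan-3-yl (2Z)-2-{(1S)-2-oxo-1-[(triethylsilyl)oxy]propyl}hexadec-2-enoate
Product: 24 (3S,4E)-2-methylidene-5-oxo-4-tetradecylideneoxolan-3-yl (2Z)-2-[(1S)-1-hydroxy-2-oxopropyl]hexadec-2-enoate (target)
Conditions: HF·pyridine, pyridine, THF, 0 °C
Reagents that add atoms: none
Why: Buffered HF·pyridine should cleave the secondary triethylsilyl ether under conditions that leave the enol lactone, the allylic ester and the α-ketol centre intact.

## Compound list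

1 | pentadec-1-yne | CCCCCCCCCCCCCC#C | starting material
2 | lithium pentadec-1-yn-1-ide | CCCCCCCCCCCCCC#[C-].[Li+] | intermediate
3 | hexadec-2-ynal | CCCCCCCCCCCCCC#CC=O | intermediate
4 | (2E)-2-(tributylstannyl)hexadec-2-enal (chain cis to CHO) | CCCCCCCCCCCCC/C=C(\C=O)[Sn](CCCC)(CCCC)CCCC | intermediate
5 | ethynyl(trimethyl)silane | C#C[Si](C)(C)C | starting material
6 | (3R,4E)-4-(tributylstannyl)-1-(trimethylsilyl)octadec-4-en-1-yn-3-ol | C[Si](C)(C)C#C[C@@H](O)/C(=C\CCCCCCCCCCCCC)[Sn](CCCC)(CCCC)CCCC | intermediate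
7 | lithium alkoxide of 6 in which SnBu3 is replaced by Li with retention of the alkene geometry | C[Si](C)(C)C#C[C@@H](O[Li])/C(=C\CCCCCCCCCCCCC)[Li] | intermediate
8 | dilithium salt (carboxylate and alkoxide) of 9 | C[Si](C)(C)C#C[C@@H]([O-])/C(=C\CCCCCCCCCCCCC)C(=O)[O-].[Li+].[Li+] | intermediate
9 | (2E)-2-[(1S)-1-hydroxy-3-(trimethylsilyl)prop-2-yn-1-yl]hexadec-2-enoic acid | C[Si](C)(C)C#C[C@@H](O)/C(=C\CCCCCCCCCCCCC)C(=O)O | intermediate
10 | (2E)-2-[(1R)-1-hydroxyprop-2-yn-1-yl]hexadec-2-enoic acid | C#C[C@@H](O)/C(=C\CCCCCCCCCCCCC)C(=O)O | intermediate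
11 | (3E,4S)-4-hydroxy-5-methylidene-3-tetradecylideneoxolan-2-one | C=C1OC(=O)/C(=C/CCCCCCCCCCCCC)[C@@H]1O | intermediate
12 | methacrolein (2-methylprop-2-enal) | CC(=C)C=O | starting material
13 | (3R)-2-methyloctadec-1-en-4-yn-3-ol | CCCCCCCCCCCCCC#C[C@H](O)C(C)=C | intermediate
14 | (3R,4Z)-2-methyl-4-(tributylstannyl)octadeca-1,4-dien-3-ol | CCCCCCCCCCCCC/C=C(/[C@H](O)C(C)=C)[Sn](CCCC)(CCCC)CCCC | intermediate
15 | lithium alkoxide of 14 in which SnBu3 is replaced by Li with retention of the alkene geometry | CCCCCCCCCCCCC/C=C(/[C@H](O[Li])C(C)=C)[Li] | intermediate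
16 | dilithium salt (carboxylate and alkoxide) of 17 | CCCCCCCCCCCCC/C=C(/[C@H]([O-])C(C)=C)C(=O)[O-].[Li+].[Li+] | intermediate
17 | (2Z)-2-[(1R)-1-hydroxy-2-methylprop-2-en-1-yl]hexadec-2-enoic acid | CCCCCCCCCCCCC/C=C(/[C@H](O)C(C)=C)C(=O)O | intermediate
18 | triethylsilyl ester of 19 | CCCCCCCCCCCCC/C=C(/[C@H](O[Si](CC)(CC)CC)C(C)=C)C(=O)O[Si](CC)(CC)CC | intermediate
19 | (2Z)-2-{(1R)-2-methyl-1-[(triethylsilyl)oxy]prop-2-en-1-yl}hexadec-2-enoic acid | CCCCCCCCCCCCC/C=C(/[C@H](O[Si](CC)(CC)CC)C(C)=C)C(=O)O | intermediate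
20 | secondary ozonide (3-methyl-1,2,4-trioxolan-3-yl in place of the isopropenyl group of 19; mixture at the ring carbon) | CCCCCCCCCCCCC/C=C(/[C@H](O[Si](CC)(CC)CC)C1(C)OCOO1)C(=O)O | intermediate
21 | (2Z)-2-{(1S)-2-oxo-1-[(triethylsilyl)oxy]propyl}hexadec-2-enoic acid | CCCCCCCCCCCCC/C=C(/[C@H](O[Si](CC)(CC)CC)C(C)=O)C(=O)O | intermediate
22 | O-acylisourea of 21 formed from EDC | CCN=C(NCCCN(C)C)OC(=O)/C(=C\CCCCCCCCCCCCC)[C@H](O[Si](CC)(CC)CC)C(C)=O | intermediate
23 | (3S,4E)-2-methylidene-5-oxo-4-tetradecylideneoxolan-3-yl (2Z)-2-{(1S)-2-oxo-1-[(triethylsilyl)oxy]propyl}hexadec-2-enoate | C=C1OC(=O)/C(=C/CCCCCCCCCCCCC)[C@@H]1OC(=O)/C(=C\CCCCCCCCCCCCC)[C@H](O[Si](CC)(CC)CC)C(C)=O | intermediate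
24 | (3S,4E)-2-methylidene-5-oxo-4-tetradecylideneoxolan-3-yl (2Z)-2-[(1S)-1-hydroxy-2-oxopropyl]hexadec-2-enoate | C=C1OC(=O)/C(=C/CCCCCCCCCCCCC)[C@@H]1OC(=O)/C(=C\CCCCCCCCCCCCC)[C@H](O)C(C)=O | target

Total step count: 11. Longest linear sequence: 7 (steps 1, 2, 3, 4, 5, 10, 11).

**Steps most likely to fail**

Step 3. Facial selectivity may be poor, or the catalysed pathway may be overtaken by the uncatalysed addition, at the hindered α-stannyl enal. The fallback sets out from 4 and separates C–C bond formation from stereocontrol. Lithium (trimethylsilyl)acetylide (from 5 and n-BuLi, THF, −78 °C) would add to 4 to give racemic (4E)-4-(tributylstannyl)-1-(trimethylsilyl)octadec-4-en-1-yn-3-ol F1. Dess–Martin oxidation would give (4E)-4-(tributylstannyl)-1-(trimethylsilyl)octadec-4-en-1-yn-3-one F2. Noyori transfer hydrogenation of this alkynyl ketone with RuCl[(S,S)-TsDPEN](p-cymene) in iPrOH would return to the route at 6.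

Step 7. In the telescoped sequence the tin–lithium exchange may be incomplete, or the alkenyllithium may be protonated before carboxylation, which would give net protodestannylation. The fallback sets out from 13, isolates the stannane 14 after the ruthenium step and installs the carboxyl carbon by carbonylation instead of through an organolithium. Hydroxyl-assisted methoxycarbonylation of 14 (Pd(OAc)2, 1,4-benzoquinone, catalytic CF3CO2H, CO 1 atm, MeOH, rt) would give methyl (2Z)-2-[(1R)-1-hydroxy-2-methylprop-2-en-1-yl]hexadec-2-enoate F3. Neutral ester cleavage with Me3SnOH (1,2-dichloroethane, 70 °C) would return to the route at 17.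

Step 10. The activated acid may epimerise at the silyloxy ketone carbon, the activated γ-keto acid may be captured in its ring form (pseudo-ester), or the hindered alcohol may be acylated so slowly that the N-acylurea forms. The fallback sets out from 1 and carries the ketone through the union as a non-enolisable dimethyl ketal. Acylation of the acetylide 2 with methyl 2,2-dimethoxypropanoate (BF3·OEt2, THF, −78 °C) would give 2,2-dimethoxyoctadec-4-yn-3-one F4. Noyori transfer hydrogenation with RuCl[(R,R)-TsDPEN](p-cymene) in iPrOH would give (3S)-2,2-dimethoxyoctadec-4-yn-3-ol F5. The trans-hydrostannation of step 7 would give (3R,4Z)-2,2-dimethoxy-4-(tributylstannyl)octadec-4-en-3-ol F6, and tin–lithium exchange followed by CO2 would give (2Z)-2-[(1S)-1-hydroxy-2,2-dimethoxypropyl]hexadec-2-enoic acid F7. Silylation as in step 8 would give (2Z)-2-{(1S)-2,2-dimethoxy-1-[(triethylsilyl)oxy]propyl}hexadec-2-enoic acid F8. Esterification with 11 as in step 10 would give (3S,4E)-2-methylidene-5-oxo-4-tetradecylideneoxolan-3-yl (2Z)-2-{(1S)-2,2-dimethoxy-1-[(triethylsilyl)oxy]propyl}hexadec-2-enoate F9. Pyridinium p-toluenesulfonate in wet acetone would then remove the silyl ether and the ketal together and return to the route at 24.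

## Further compounds

F1 | step 3 | rac-(4E)-4-(tributylstannyl)-1-(trimethylsilyl)octadec-4-en-1-yn-3-ol | C[Si](C)(C)C#CC(O)/C(=C\CCCCCCCCCCCCC)[Sn](CCCC)(CCCC)CCCC
F2 | step 3 | (4E)-4-(tributylstannyl)-1-(trimethylsilyl)octadec-4-en-1-yn-3-one | C[Si](C)(C)C#CC(=O)/C(=C\CCCCCCCCCCCCC)[Sn](CCCC)(CCCC)CCCC
F3 | step 7 | methyl (2Z)-2-[(1R)-1-hydroxy-2-methylprop-2-en-1-yl]hexadec-2-enoate | CCCCCCCCCCCCC/C=C(/[C@H](O)C(C)=C)C(=O)OC
F4 | step 10 | 2,2-dimethoxyoctadec-4-yn-3-one | CCCCCCCCCCCCCC#CC(=O)C(C)(OC)OC
F5 | step 10 | (3S)-2,2-dimethoxyoctadec-4-yn-3-ol | CCCCCCCCCCCCCC#C[C@H](O)C(C)(OC)OC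
F6 | step 10 | (3R,4Z)-2,2-dimethoxy-4-(tributylstannyl)octadec-4-en-3-ol | CCCCCCCCCCCCC/C=C(/[C@H](O)C(C)(OC)OC)[Sn](CCCC)(CCCC)CCCC
F7 | step 10 | (2Z)-2-[(1S)-1-hydroxy-2,2-dimethoxypropyl]hexadec-2-enoic acid | CCCCCCCCCCCCC/C=C(/[C@H](O)C(C)(OC)OC)C(=O)O
F8 | step 10 | (2Z)-2-{(1S)-2,2-dimethoxy-1-[(triethylsilyl)oxy]propyl}hexadec-2-enoic acid | CCCCCCCCCCCCC/C=C(/[C@H](O[Si](CC)(CC)CC)C(C)(OC)OC)C(=O)O
F9 | step 10 | (3S,4E)-2-methylidene-5-oxo-4-tetradecylideneoxolan-3-yl (2Z)-2-{(1S)-2,2-dimethoxy-1-[(triethylsilyl)oxy]propyl}hexadec-2-enoate | C=C1OC(=O)/C(=C/CCCCCCCCCCCCC)[C@@H]1OC(=O)/C(=C\CCCCCCCCCCCCC)[C@H](O[Si](CC)(CC)CC)C(C)(OC)OC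
A1 | direct plan | (3S,4S)-3-tetradecyl-4-[(trimethylsilyl)ethynyl]oxetan-2-one | O=C1O[C@H](C#C[Si](C)(C)C)[C@@H]1CCCCCCCCCCCCCC
A2 | direct plan | (3Z,4S)-3-tetradecylidene-4-[(trimethylsilyl)ethynyl]oxetan-2-one | CCCCCCCCCCCCC/C=C1\C(=O)O[C@@H]1C#C[Si](C)(C)C
A3 | direct plan | (3E,4S)-3-tetradecylidene-4-[(trimethylsilyl)ethynyl]oxetan-2-one | CCCCCCCCCCCCC/C=C1/C(=O)O[C@@H]1C#C[Si](C)(C)C
A4 | direct plan | (2E)-2-[(1R)-1-hydroxyprop-2-yn-1-yl]hexadec-2-enoic acid | OC(=O)/C(=C/CCCCCCCCCCCCC)[C@H](O)C#C
A5 | direct plan | (3S,4E)-2-methylidene-5-oxo-4-tetradecylideneoxolan-3-yl (2Z)-2-[(1R)-1-hydroxyprop-2-yn-1-yl]hexadec-2-enoate | C=C1OC(=O)/C(=C/CCCCCCCCCCCCC)[C@@H]1OC(=O)/C(=C\CCCCCCCCCCCCC)[C@H](O)C#C
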